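**Retrosynthetic overview**
1. The five-membered hemiketal ring of the target (O1–C2–C3–C3a–C7a) is traced back to the six-membered pyranone ring of the 3-alkyl-4-hydroxy-5-methylcoumarin 9; the lactone carbonyl carbon is excised as CO2 in an aerobic oxidative ring contraction, which is the last step and needs no protecting groups.
2. Enabling feature: in 9 the enol carbon C3 of the pyranone ring sits between the C4 enol and the aryl-ester carbonyl C2, whose ring oxygen O1 is a phenoxide leaving group; C3 takes up O2, the peroxide closes on C2 and expels O1, C2 leaves as CO2, and O1 re-closes on the new ketone.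
3. The six-membered lactone is a temporary ring: its extra carbon makes C3 a soft carbon nucleophile, so the C2–C1' bond of the target is made by palladium-catalysed C-allylation of 4-hydroxy-5-methylcoumarin 8 with (8R)-8-hydroxyfarnesyl acetate 5, at a carbon that ends as an electrophilic ketone/hemiketal carbon.
4. Side chain 5: geranyl acetate, E-selective allylic oxidation to the C8 aldehyde, catalytic asymmetric allylation (sets C8' as R), cross-metathesis to the prenyl terminus.
5. Ring order: benzene ring purchased; pyranone ring closed in step 5; furanone ring formed from it by contraction in step 7.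

Key step: step 7

Assumption: the hemiketal carbon C2 can epimerise by ring–chain tautomerism through the open 1,2-diketone; it is taken to be configurationally stable in neutral aprotic media, so it is created in the last step, the (2R) epimer is isolated on a chiral phase without acid or base, and the (2S) epimer is recycled by amine-catalysed re-equilibration.

**Step 1**
Reactants: 1 geranyl acetate
Product: 2 (2E,6E)-8-hydroxy-3,7-dimethylocta-2,6-dien-1-yl acetate
Conditions: SeO2 (0.1 equiv), t-BuOOH (2.5 equiv), salicylic acid (0.1 equiv), CH2Cl2, 23 °C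
Reagents that add atoms: tert-butyl hydroperoxide, CC(C)(C)OO (terminal oxygen source; the oxygen is passed on through selenium dioxide, O=[Se]=O)
Why: Catalytic SeO2 allylic oxidation (ene reaction, then [2,3]-sigmatropic shift) should attack the (E)-methyl group of the remote, more electron-rich trisubstituted alkene and give the (E)-allylic alcohol, the alkene next to the acetate being deactivated.

**Step 2**
Reactants: 2 (2E,6E)-8-hydroxy-3,7-dimethylocta-2,6-dien-1-yl acetate
Product: 3 (2E,6E)-3,7-dimethyl-8-oxoocta-2,6-dien-1-yl acetate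
Conditions: MnO2 (15 equiv), CH2Cl2, 23 °C
Reagents that add atoms: none
Why: MnO2 oxidation is selective for allylic alcohols and should stop at the (E)-enal without isomerisation; the acetate is inert.

**Step 3**
Reactants: 3 (2E,6E)-3,7-dimethyl-8-oxoocta-2,6-dien-1-yl acetate
Product: 4 (2E,6E,8R)-8-hydroxy-3,7-dimethylundeca-2,6,10-trien-1-yl acetate
Conditions: allylB(pin) (1.2 equiv), (R)-3,3'-bis(2,4,6-triisopropylphenyl)-1,1'-binaphthyl-2,2'-diyl hydrogen phosphate (5 mol%), toluene, −30 °C
Reagents that add atoms: allylboronic acid pinacol ester, C=CCB1OC(C)(C)C(C)(C)O1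
Why: Chiral phosphoric acid-catalysed allylboration through a closed chair-like six-membered transition state; the (R)-acid is expected to deliver the allyl group to the Re face of the enal (the sense known for aryl and alkenyl aldehydes), which sets C8 as R, while the acetate and the trisubstituted alkenes do not react.

**Step 4**
Reactants: 4 (2E,6E,8R)-8-hydroxy-3,7-dimethylundeca-2,6,10-trien-1-yl acetate
Product: 5 (2E,6E,8R)-8-hydroxy-3,7,11-trimethyldodeca-2,6,10-trien-1-yl acetate
Conditions: second-generation Grubbs catalyst [RuCl2(=CHPh)(PCy3)(H2IMes)] (5 mol%), 2-methyl-2-butene (excess), CH2Cl2, 40 °C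
Reagents that add atoms: 2-methyl-2-butene, CC=C(C)C
Why: Olefin cross-metathesis of the terminal alkene with excess 2-methyl-2-butene should turn the allyl group into the prenyl terminus; the two trisubstituted alkenes of 4 are too hindered to take part and the carbinol centre is not touched.

**Step 5**
Reactants: 6 1-(2-hydroxy-6-methylphenyl)ethanone
Product: 8 4-hydroxy-5-methyl-2H-chromen-2-one, via β-keto ester 7 (not isolated)
Conditions: NaH (3 equiv), (EtO)2CO, toluene, 110 °C; then aq. HCl
Reagents that add atoms: diethyl carbonate, CCOC(=O)OCC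
Why: Claisen-type C-ethoxycarbonylation of the ketone enolate by diethyl carbonate, then lactonisation of β-keto ester 7 onto the phenoxide, closes the six-membered pyranone ring (standard 4-hydroxycoumarin synthesis).

**Step 6**
Reactants: 5 (2E,6E,8R)-8-hydroxy-3,7,11-trimethyldodeca-2,6,10-trien-1-yl acetate; 8 4-hydroxy-5-methyl-2H-chromen-2-one (1.5 equiv)
Product: 9 4-hydroxy-3-[(2E,6E,8R)-8-hydroxy-3,7,11-trimethyldodeca-2,6,10-trien-1-yl]-5-methyl-2H-chromen-2-one
Conditions: Pd(PPh3)4 (5 mol%), Et3N (1.5 equiv), THF, 40 °C; work-up at pH 4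
Reagents that add atoms: none
Why: Tsuji–Trost allylic alkylation: zerovalent palladium ionises the primary allylic acetate and the soft coumarin enolate should attack the less hindered CH2 terminus through C3 (O-allylation is reversible under the conditions), with the E geometry kept because alkylation is faster than syn–anti exchange; the unactivated secondary alcohol is not ionised.

**Step 7**
Reactants: 9 4-hydroxy-3-[(2E,6E,8R)-8-hydroxy-3,7,11-trimethyldodeca-2,6,10-trien-1-yl]-5-methyl-2H-chromen-2-one
Product: 13 (2R)-2-hydroxy-2-[(2E,6E,8R)-8-hydroxy-3,7,11-trimethyldodeca-2,6,10-trien-1-yl]-4-methyl-1-benzofuran-3(2H)-one, via C3 hydroperoxide 10 (not isolated), via dioxetanone 11 (not isolated), via open-chain 1,2-diketone 12 (not isolated)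
Conditions: O2 (1 atm), Cu(OAc)2 (10 mol%), 2,2'-bipyridine (10 mol%), MeCN, 25 °C; neutral work-up; HPLC on amylose tris(3,5-dimethylphenylcarbamate), hexane/i-PrOH
Reagents that add atoms: dioxygen, O=O
Why: Divalent copper oxidises the acidic enol of 9 at C3 and O2 is trapped there to give hydroperoxide 10, whose peroxy oxygen adds to the neighbouring aryl-ester carbonyl C2 and expels phenoxide O1 (the pyranone ring opens) to give dioxetanone 11; 11 loses CO2 to give diketone 12, and O1 re-closes on the new ketone, so the furanone ring has one ring atom fewer than the lactone it came from. The closest known reaction types are the aerobic oxidative decarboxylative ring contraction of 3-substituted 4-hydroxycoumarins to 2-hydroxybenzofuran-3(2H)-ones and the dioxetanone decarboxylation of α-hydroperoxy aryl esters. The only ring closed is the furanone ring, by 5-exo-trig addition of the phenol oxygen to the highly electrophilic 1,2-dicarbonyl, the five-membered hemiketal being the stable tautomer. The new stereocentre C2 arises in this hemiketalisation with no internal control element (C8' is eight bonds away), so both C2 epimers are expected; the (2R) epimer is taken on the chiral phase and the (2S) epimer is re-equilibrated with a trace of Et3N and recycled. The step needs chemoselectivity for the enol over three trisubstituted alkenes and a secondary allylic alcohol, which triplet O2 with a one-electron copper shuttle should provide (no peracid, no singlet oxygen, no nitroxyl), and C2–C3 rather than C3–C4 scission, which is secured because the aryl-ester carbonyl with its phenoxide leaving group is a better acceptor than the C4 ketone, hindered by the ortho methyl group and deactivated by conjugation with O1.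

**Compound list**
1 | geranyl acetate, (2E)-3,7-dimethylocta-2,6-dien-1-yl acetate | CC(C)=CCC/C(C)=C/COC(C)=O | starting material
2 | (2E,6E)-8-hydroxy-3,7-dimethylocta-2,6-dien-1-yl acetate | OC/C(C)=C/CC/C(C)=C/COC(C)=O | intermediate
3 | (2E,6E)-3,7-dimethyl-8-oxoocta-2,6-dien-1-yl acetate | O=C/C(C)=C/CC/C(C)=C/COC(C)=O | intermediate
4 | (2E,6E,8R)-8-hydroxy-3,7-dimethylundeca-2,6,10-trien-1-yl acetate | C=CC[C@@H](O)/C(C)=C/CC/C(C)=C/COC(C)=O | intermediate
5 | (2E,6E,8R)-8-hydroxy-3,7,11-trimethyldodeca-2,6,10-trien-1-yl acetate | CC(C)=CC[C@@H](O)/C(C)=C/CC/C(C)=C/COC(C)=O | intermediate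
6 | 1-(2-hydroxy-6-methylphenyl)ethanone | CC(=O)c1c(C)cccc1O | starting material
7 | ethyl 3-(2-hydroxy-6-methylphenyl)-3-oxopropanoate | CCOC(=O)CC(=O)c1c(C)cccc1O | intermediate (not isolated)
8 | 4-hydroxy-5-methyl-2H-chromen-2-one | Cc1cccc2oc(=O)cc(O)c12 | intermediate
9 | 4-hydroxy-3-[(2E,6E,8R)-8-hydroxy-3,7,11-trimethyldodeca-2,6,10-trien-1-yl]-5-methyl-2H-chromen-2-one | CC(C)=CC[C@@H](O)/C(C)=C/CC/C(C)=C/Cc1c(O)c2c(C)cccc2oc1=O | intermediate
10 | 3-hydroperoxy-3-[(2E,6E,8R)-8-hydroxy-3,7,11-trimethyldodeca-2,6,10-trien-1-yl]-5-methylchromane-2,4-dione (both C3 epimers) | CC(C)=CC[C@@H](O)/C(C)=C/CC/C(C)=C/CC1(OO)C(=O)Oc2cccc(C)c2C1=O | intermediate (not isolated)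
11 | 4-(2-hydroxy-6-methylbenzoyl)-4-[(2E,6E,8R)-8-hydroxy-3,7,11-trimethyldodeca-2,6,10-trien-1-yl]-1,2-dioxetan-3-one (both C4 epimers) | CC(C)=CC[C@@H](O)/C(C)=C/CC/C(C)=C/CC1(OOC1=O)C(=O)c1c(C)cccc1O | intermediate (not isolated)
12 | (4E,8E,10R)-10-hydroxy-1-(2-hydroxy-6-methylphenyl)-5,9,13-trimethyltetradeca-4,8,12-triene-1,2-dione | CC(C)=CC[C@@H](O)/C(C)=C/CC/C(C)=C/CC(=O)C(=O)c1c(C)cccc1O | intermediate (not isolated)
13 | (2R)-2-hydroxy-2-[(2E,6E,8R)-8-hydroxy-3,7,11-trimethyldodeca-2,6,10-trien-1-yl]-4-methyl-1-benzofuran-3(2H)-one | CC(C)=CC[C@@H](O)/C(C)=C/CC/C(C)=C/C[C@@]1(O)Oc2cccc(C)c2C1=O | target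

Total step count: 7. Longest linear sequence: 6 steps (steps 1, 2, 3, 4, 6, 7); the coumarin branch is 1 step (step 5) before the union.

**Steps most likely to fail**

Step 7. The C3 hydroperoxide may be diverted: reduction to the tertiary alcohol, alkoxyl-radical fragmentation with loss of the allylic chain, scission on the C4 side, or autoxidation at the allylic positions of the chain. The step also gives no control at C2. The fallback is a stepwise ring contraction by two-electron chemistry, setting out from 9. Hydroxylation of the enolate with 2-(phenylsulfonyl)-3-phenyloxaziridine (Davis reagent, K2CO3, THF, 0 °C), which leaves the alkenes alone, should give 3-hydroxy-3-[(2E,6E,8R)-8-hydroxy-3,7,11-trimethyldodeca-2,6,10-trien-1-yl]-5-methylchromane-2,4-dione F1. LiOH in THF/H2O under argon opens the lactone to 2-hydroxy-2-[(2E,6E,8R)-8-hydroxy-3,7,11-trimethyldodeca-2,6,10-trien-1-yl]-3-(2-hydroxy-6-methylphenyl)-3-oxopropanoic acid F2. This β-keto acid loses CO2 in the flask to give the α-ketol (4E,8E,10R)-2,10-dihydroxy-1-(2-hydroxy-6-methylphenyl)-5,9,13-trimethyltetradeca-4,8,12-trien-1-one F3. Acyloin oxidation with Cu(OAc)2 (2.2 equiv) in MeOH/H2O at 50 °C, which spares the isolated secondary alcohol, should give diketone 12, which closes to 13, where the fallback rejoins the route.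

Step 6. The ionised allyl unit may lose its E geometry by syn–anti exchange, be attacked at the tertiary terminus, or be taken up at oxygen or twice at C3. The fallback makes the C–C bond by SN2 alkylation and builds the pyranone ring afterwards, setting out from 5 and 6.
- Silylation of 5 (TBSCl, imidazole, DMF) should give (2E,6E,8R)-8-[(tert-butyldimethylsilyl)oxy]-3,7,11-trimethyldodeca-2,6,10-trien-1-yl acetate F4.
- Methanolysis (K2CO3, MeOH) gives (2E,6E,8R)-8-[(tert-butyldimethylsilyl)oxy]-3,7,11-trimethyldodeca-2,6,10-trien-1-ol F5.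
- Appel bromination (CBr4, PPh3, CH2Cl2, 0 °C) gives [(2E,6E,8R)-1-bromo-3,7,11-trimethyldodeca-2,6,10-trien-8-yl]oxy(tert-butyl)dimethylsilane F6.
- The dianion of 6 (LDA 2.2 equiv, THF, −78 to 0 °C) is alkylated by F6 to (4E,8E,10R)-10-[(tert-butyldimethylsilyl)oxy]-1-(2-hydroxy-6-methylphenyl)-5,9,13-trimethyltetradeca-4,8,12-trien-1-one F7; no ionised allyl species is involved, so linear connectivity and E geometry are fixed.
- NaH/(EtO)2CO in toluene at 110 °C, as in step 5, leads through ethyl (4E,8E,10R)-10-[(tert-butyldimethylsilyl)oxy]-2-(2-hydroxy-6-methylbenzoyl)-5,9,13-trimethyltetradeca-4,8,12-trienoate F8 to 3-{(2E,6E,8R)-8-[(tert-butyldimethylsilyl)oxy]-3,7,11-trimethyldodeca-2,6,10-trien-1-yl}-4-hydroxy-5-methyl-2H-chromen-2-one F9.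
- Desilylation (TBAF, THF) returns to the route at 9.

Step 3. Facial selectivity on the α-methyl enal may be insufficient. The fallback sets the carbinol centre by reduction instead of C–C bond formation, setting out from 3. Uncatalysed addition of allylB(pin) (toluene, 23 °C) gives racemic (2E,6E)-8-hydroxy-3,7-dimethylundeca-2,6,10-trien-1-yl acetate F10. Dess–Martin periodinane with NaHCO3 (CH2Cl2, 0 °C) gives (2E,6E)-3,7-dimethyl-8-oxoundeca-2,6,10-trien-1-yl acetate F11. Corey–Bakshi–Shibata reduction with (S)-2-methyl-CBS-oxazaborolidine and catecholborane (toluene, −78 °C), with the α-methylalkenyl group as the large substituent, should give the R alcohol and return to the route at 4.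

**Further compounds**
F1 | step 7 | 3-hydroxy-3-[(2E,6E,8R)-8-hydroxy-3,7,11-trimethyldodeca-2,6,10-trien-1-yl]-5-methylchromane-2,4-dione (both C3 epimers) | CC(C)=CC[C@@H](O)/C(C)=C/CC/C(C)=C/CC1(O)C(=O)Oc2cccc(C)c2C1=O
F2 | step 7 | 2-hydroxy-2-[(2E,6E,8R)-8-hydroxy-3,7,11-trimethyldodeca-2,6,10-trien-1-yl]-3-(2-hydroxy-6-methylphenyl)-3-oxopropanoic acid (both C2 epimers) | CC(C)=CC[C@@H](O)/C(C)=C/CC/C(C)=C/CC(O)(C(=O)O)C(=O)c1c(C)cccc1O
F3 | step 7 | (4E,8E,10R)-2,10-dihydroxy-1-(2-hydroxy-6-methylphenyl)-5,9,13-trimethyltetradeca-4,8,12-trien-1-one (both C2 epimers) | CC(C)=CC[C@@H](O)/C(C)=C/CC/C(C)=C/CC(O)C(=O)c1c(C)cccc1O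
F4 | step 6 | (2E,6E,8R)-8-[(tert-butyldimethylsilyl)oxy]-3,7,11-trimethyldodeca-2,6,10-trien-1-yl acetate | CC(C)=CC[C@@H](O[Si](C)(C)C(C)(C)C)/C(C)=C/CC/C(C)=C/COC(C)=O
F5 | step 6 | (2E,6E,8R)-8-[(tert-butyldimethylsilyl)oxy]-3,7,11-trimethyldodeca-2,6,10-trien-1-ol | CC(C)=CC[C@@H](O[Si](C)(C)C(C)(C)C)/C(C)=C/CC/C(C)=C/CO
F6 | step 6 | [(2E,6E,8R)-1-bromo-3,7,11-trimethyldodeca-2,6,10-trien-8-yl]oxy(tert-butyl)dimethylsilane | CC(C)=CC[C@@H](O[Si](C)(C)C(C)(C)C)/C(C)=C/CC/C(C)=C/CBr
F7 | step 6 | (4E,8E,10R)-10-[(tert-butyldimethylsilyl)oxy]-1-(2-hydroxy-6-methylphenyl)-5,9,13-trimethyltetradeca-4,8,12-trien-1-one | CC(C)=CC[C@@H](O[Si](C)(C)C(C)(C)C)/C(C)=C/CC/C(C)=C/CCC(=O)c1c(C)cccc1O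
F8 | step 6 | ethyl (4E,8E,10R)-10-[(tert-butyldimethylsilyl)oxy]-2-(2-hydroxy-6-methylbenzoyl)-5,9,13-trimethyltetradeca-4,8,12-trienoate (both C2 epimers) | CC(C)=CC[C@@H](O[Si](C)(C)C(C)(C)C)/C(C)=C/CC/C(C)=C/CC(C(=O)OCC)C(=O)c1c(C)cccc1O
F9 | step 6 | 3-{(2E,6E,8R)-8-[(tert-butyldimethylsilyl)oxy]-3,7,11-trimethyldodeca-2,6,10-trien-1-yl}-4-hydroxy-5-methyl-2H-chromen-2-one | CC(C)=CC[C@@H](O[Si](C)(C)C(C)(C)C)/C(C)=C/CC/C(C)=C/Cc1c(O)c2c(C)cccc2oc1=O
F10 | step 3 | (2E,6E)-8-hydroxy-3,7-dimethylundeca-2,6,10-trien-1-yl acetate (racemic) | C=CCC(O)/C(C)=C/CC/C(C)=C/COC(C)=O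
F11 | step 3 | (2E,6E)-3,7-dimethyl-8-oxoundeca-2,6,10-trien-1-yl acetate | C=CCC(=O)/C(C)=C/CC/C(C)=C/COC(C)=O
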